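**Retrosynthetic overview**
Numbering: ring A is C1 (C=O), C2 (bears CH2CO2Me), C3 (=CH), C4 (CHOH), C5 (CH bearing the chain), C6 (CH2). The chain starts at C1'.
Late cuts: C1'–C2' by nickel decarboxylative alkenylation of a C5–CH2CO2H arm with the all-E C19 alkenyl iodide; C2–CH2CO2Me from a 2-iodoenone and the zinc enolate of methyl acetate; C1=O by allylic oxidation of a C2=C3 cyclohexene.
Feature used: the C4 oxygen and C1' are cis on ring A. O–C4–C5–C1' plus the carboxyl carbon of the arm therefore form a cis-fused γ-lactone (ring B), which the target lacks but which enforces this relation.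
Key cut: the C4–O bond of ring B, formed together with C3–Br, by enantioselective desymmetrising bromolactonisation of achiral 2-(cyclohexa-2,5-dienyl)acetic acid. That acid comes from benzoic acid by Birch reduction and one-carbon homologation.
Ring order: ring A is the dearomatised benzene ring (step 1); ring B is closed in step 4 and opened again in step 7.

Key step: step 4

In step 4 the catalyst is whichever pseudoenantiomer selects the alkene that leads to the bromolactone drawn.
Abbreviation: TBS = tert-butyldimethylsilyl. Atom labels C1–C6 and C1' follow the numbering above throughout.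

**Step 1**
Reactants: 1 benzoic acid
Product: 2 cyclohexa-2,5-diene-1-carboxylic acid
Conditions: Na, liq. NH3, EtOH, −78 to −33 °C; NH4Cl; aq. HCl
Reagents that add atoms: none
Why: Birch reduction of a benzoate, in which the carboxylate-stabilised anions are protonated at the ipso and para carbons, so the unconjugated 1,4-dihydro acid should result as in the long-established large-scale preparation.

**Step 2**
Reactants: 2 cyclohexa-2,5-diene-1-carboxylic acid
Product: 4 1-(cyclohexa-2,5-dien-1-yl)-2-diazoethan-1-one, via cyclohexa-2,5-diene-1-carbonyl chloride 3 (not isolated)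
Conditions: (COCl)2, DMF (cat.), CH2Cl2, 0 °C to rt, concentrate; CH2N2 (3 equiv), Et2O, 0 °C
Reagents that add atoms: oxalyl chloride ClC(=O)C(=O)Cl (chlorine held only in 3); diazomethane C=[N+]=[N-]
Why: First half of the Arndt–Eistert homologation, an acylation of diazomethane in which excess diazomethane is the only base and the temperature stays low, so the doubly allylic α-hydrogen is not removed and the diene stays unconjugated.

**Step 3**
Reactants: 4 1-(cyclohexa-2,5-dien-1-yl)-2-diazoethan-1-one
Product: 6 2-(cyclohexa-2,5-dien-1-yl)acetic acid, via dienylketene 5 (not isolated)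
Conditions: hν (365 nm), THF/H2O 4:1, rt
Reagents that add atoms: water O
Why: Photochemical Wolff rearrangement, in which loss of N2 with a 1,2-shift of the ring carbon gives the ketene that water captures, while the absence of base and of metal carbenoids avoids diene isomerisation and intramolecular cyclopropanation.

**Step 4**
Reactants: 6 2-(cyclohexa-2,5-dien-1-yl)acetic acid
Product: 7 (3aR,7R,7aR)-7-bromo-3a,6,7,7a-tetrahydro-1-benzofuran-2(3H)-one (cis-fused bromolactone: O on C4 and C1' on the same face; Br on C3 trans to O; C1=C6 intact)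
Conditions: NBS (1.05 equiv), O-(quinin-9-yl) or O-(quinidin-9-yl) N-(2,4-dimethoxyphenyl)thiocarbamate (10 mol %, the one that furnishes 7), CHCl3/toluene 1:2, −78 °C, dark
Reagents that add atoms: N-bromosuccinimide O=C1CCC(=O)N1Br
Why: The quinuclidine nitrogen of the catalyst holds 6 as a carboxylate ion pair while the thiocarbamate N–H/C=S unit binds and polarises NBS, so bromine is passed to the C3=C4 alkene on the ring face away from the arm and the carboxylate oxygen attacks C4 from the opposite face, an anti addition through a bromonium-like transition state. The closest known reactions are the amine-catalysed enantioselective bromolactonisation of cis-1,2-disubstituted alkenoic acids, the desymmetrising bromolactonisation of Birch-derived cyclohexa-2,5-dienes, and the racemic halolactonisation of cyclohex-2-enylacetic acid to the same cis-fused skeleton. Ring B (O, C=O, C1', C5, C4) closes in the 5-exo-trig mode, because 6-endo attack at C3 would give a strained bridged δ-lactone. C4 is set by the one-carbon tether, which can deliver oxygen only to the face that carries C1' (cis fusion); C3 is set by the anti opening (Br trans to O); C5 becomes stereogenic, and the absolute sense of all three centres is fixed, by the catalyst's choice between the two enantiotopic alkenes. The step needs group selectivity, mono-addition and no aromatisation; these rest on the catalyst, on one equivalent of NBS at −78 °C without light, and on the fact that the remaining C1=C6 alkene has lost its internal nucleophile.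

**Step 5**
Reactants: 7 bromolactone
Product: 8 (3aS,7R,7aR)-7-bromohexahydro-1-benzofuran-2(3H)-one
Conditions: KO2CN=NCO2K, AcOH, MeOH, 0 °C to rt
Reagents that add atoms: none
Why: Diimide reduction, a concerted syn transfer of two hydrogens to the unpolarised C1=C6 alkene that leaves the C3–Br bond and the lactone untouched and removes the risk of aromatisation in the next step (the C5 descriptor changes through CIP priorities only).

**Step 6**
Reactants: 8 saturated bromolactone
Product: 9 (3aS,7aR)-3a,4,5,7a-tetrahydro-1-benzofuran-2(3H)-one (C2=C3 alkene)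
Conditions: DBU, toluene, 100 °C
Reagents that add atoms: none
Why: E2 elimination in which, with bromine axial, only a C2 hydrogen is antiperiplanar (the C4 hydrogen is cis to bromine), so the C2=C3 alkene and no enol ester should form, as known for the halolactones of cyclohex-2-enylacetic acid, with C4 and C5 untouched.

**Step 7**
Reactants: 9 unsaturated lactone
Product: 10 (1R,6S)-6-(2-hydroxyethyl)cyclohex-2-en-1-ol
Conditions: LiAlH4, THF, 0 °C
Reagents that add atoms: none
Why: Hydride reduction of the lactone, chosen over hydrolysis because the cis γ-hydroxy acid would close again on acidification whereas the diol cannot, and because the arm is thereby masked in a form that survives the later oxidation and organozinc steps.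

**Step 8**
Reactants: 10 diol
Product: 11 (1R,6S)-1-(TBSO)-6-[2-(TBSO)ethyl]cyclohex-2-ene
Conditions: TBSCl (2.5 equiv), imidazole, DMF, rt
Reagents that add atoms: tert-butyldimethylsilyl chloride CC(C)(C)[Si](C)(C)Cl
Why: Standard imidazole-promoted silylation of both hydroxyls, whose silyl ethers differ enough in hindrance to be told apart again in step 12.

**Step 9**
Reactants: 11 bis-silyl ether
Product: 12 (4R,5R)-4-(TBSO)-5-[2-(TBSO)ethyl]cyclohex-2-en-1-one
Conditions: Rh2(cap)4 (1 mol %), tBuOOH (5 equiv, decane), K2CO3 (0.5 equiv), CH2Cl2, rt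
Reagents that add atoms: tert-butyl hydroperoxide CC(C)(C)OO
Why: Allylic C–H oxidation by the tert-butylperoxy radical (dirhodium tetracaprolactamate/tBuOOH), in which hydrogen is taken from the open C1 methylene and oxygen is placed at C1 and not C3 of the allyl radical because C3 is flanked by the C4 silyloxy group, while C4–H is shielded by silicon and poorly aligned with the π bond.

**Step 10**
Reactants: 12 enone
Product: 13 (4R,5R)-4-(TBSO)-5-[2-(TBSO)ethyl]-2-iodocyclohex-2-en-1-one
Conditions: I2, pyridine/CH2Cl2 1:1, 0 °C to rt
Reagents that add atoms: iodine II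
Why: α-Iodination of an enone by the iodine/pyridine protocol (a Baylis–Hillman-type addition, iodination and elimination sequence), well used on 4-silyloxycyclohexenones and too weakly basic to epimerise C4.

**Step 11**
Reactants: 13 iodoenone; 14 methyl bromoacetate
Product: 16 methyl 2-{(3R,4R)-3-(TBSO)-4-[2-(TBSO)ethyl]-6-oxocyclohex-1-en-1-yl}acetate, via bromo(2-methoxy-2-oxoethyl)zinc 15 (not isolated)
Conditions: 14, Zn dust (TMSCl-activated), THF, 40 °C; then slow addition (1.4 equiv) to 13, Pd(PtBu3)2 (5 mol %), THF, 0 °C to rt
Reagents that add atoms: zinc [Zn] (held only in 15)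
Why: Negishi-type coupling of a Reformatsky reagent, in which fast oxidative addition of zerovalent palladium to the C2–I bond, transmetalation and reductive elimination from the bulky electron-rich phosphine complex should outrun carbonyl addition of the zinc enolate at low temperature, as they do with keto-substituted aryl halides and in couplings of α-iodoenones with other organozincs.

**Step 12**
Reactants: 16 bis-silyl ether ester
Product: 17 methyl 2-[(3R,4R)-3-(TBSO)-4-(2-hydroxyethyl)-6-oxocyclohex-1-en-1-yl]acetate
Conditions: camphorsulfonic acid (10 mol %), MeOH/CH2Cl2 1:1, 0 °C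
Reagents that add atoms: none
Why: Acid-catalysed methanolysis sorts silyl ethers by hindrance, so the primary TBS ether should be lost well before the secondary one next to the C5 branch, and methanol cannot scramble a methyl ester.

**Step 13**
Reactants: 17 primary alcohol
Product: 19 2-[(1S,6R)-6-(TBSO)-4-(2-methoxy-2-oxoethyl)-3-oxocyclohex-4-en-1-yl]acetic acid, via arm aldehyde 18 (not isolated)
Conditions: TEMPO (20 mol %), PhI(OAc)2 (2.5 equiv), MeCN/H2O 1:1, rt
Reagents that add atoms: water O
Why: Oxoammonium oxidation of the alcohol to the aldehyde, whose hydrate is oxidised on to the acid, in a mildly acidic medium that spares enone, methyl ester and secondary silyl ether (the C5 descriptor changes through CIP priorities only).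

**Step 14**
Reactants: 19 acid
Product: 20 1,3-dioxoisoindolin-2-yl 2-[(1S,6R)-6-(TBSO)-4-(2-methoxy-2-oxoethyl)-3-oxocyclohex-4-en-1-yl]acetate
Conditions: N-hydroxyphthalimide, DIC, DMAP (10 mol %), CH2Cl2, rt
Reagents that add atoms: N-hydroxyphthalimide O=C1c2ccccc2C(=O)N1O
Why: Steglich-type carbodiimide esterification gives the redox-active ester under near-neutral conditions that touch no stereocentre.

**Step 15**
Reactants: 21 1-(trimethylsilyl)propyne; 22 (2E,6E)-farnesyl bromide
Product: 24 trimethyl[(5E,9E)-6,10,14-trimethylpentadeca-5,9,13-trien-1-yn-1-yl]silane, via 3-(trimethylsilyl)prop-2-yn-1-yllithium 23 (not isolated)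
Conditions: n-BuLi, THF, −78 to −20 °C; then 22, −78 °C to rt
Reagents that add atoms: n-butyllithium [Li]CCCC (lithium held only in 23)
Why: SN2 alkylation of a silyl-capped propargyllithium by a primary allylic bromide, in which silicon blocks the alkyne terminus and favours the propargylic over the allenic product, and both alkene geometries are retained.

**Step 16**
Reactants: 24 silyl enyne
Product: 25 (5E,9E)-6,10,14-trimethylpentadeca-5,9,13-trien-1-yne
Conditions: K2CO3 (0.2 equiv), MeOH/THF, rt
Reagents that add atoms: none
Why: Methoxide-catalysed protodesilylation of an alkynylsilane, which is inert towards the isolated trisubstituted alkenes.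

**Step 17**
Reactants: 25 terminal alkyne
Product: 27 (1E,5E,9E)-1-iodo-2,6,10,14-tetramethylpentadeca-1,5,9,13-tetraene, via (E)-alkenyldimethylalane 26 (not isolated)
Conditions: Me3Al (2 equiv), Cp2ZrCl2 (25 mol %), CH2Cl2, 0 °C to rt; I2, THF, −30 to 0 °C
Reagents that add atoms: trimethylaluminium C[Al](C)C; iodine II
Why: Negishi zirconium-catalysed carboalumination adds methyl and aluminium syn across the terminal alkyne with aluminium at the terminus, and iodinolysis with retention fixes the E geometry of the future C2'=C3' alkene, while the other alkenes do not react.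

**Step 18**
Reactants: 20 redox-active ester; 27 alkenyl iodide (1.5 equiv)
Product: 28 methyl 2-{(3R,4R)-3-(TBSO)-6-oxo-4-[(2E,6E,10E)-3,7,11,15-tetramethylhexadeca-2,6,10,14-tetraen-1-yl]cyclohex-1-en-1-yl}acetate
Conditions: NiCl2·6H2O (20 mol %), 2,2'-bipyridine (20 mol %), AgNO3 (0.3 equiv), DMF, Mg anode, RVC cathode, constant current, rt
Reagents that add atoms: none
Why: Nickel-electrocatalytic decarboxylative alkenylation, established for primary redox-active esters and E-trisubstituted alkenyl iodides in polyene assembly, in which one-electron reduction of 20 releases CO2, phthalimide anion and the C1' radical, the alkenylnickel species from 27 captures it, and reductive elimination forms C1'–C2' with retained geometry, at potentials well short of enone reduction and without making C5 a radical centre.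

**Step 19**
Reactants: 28 silyl ether
Product: 29 methyl 2-{(3R,4R)-3-hydroxy-6-oxo-4-[(2E,6E,10E)-3,7,11,15-tetramethylhexadeca-2,6,10,14-tetraen-1-yl]cyclohex-1-en-1-yl}acetate (CNP0274044.1)
Conditions: HF·pyridine, pyridine, THF, 0 °C to rt
Reagents that add atoms: none
Why: Fluoride desilylation in a buffered, weakly acidic medium avoids the basic conditions that could epimerise C4 or shift the C2=C3 alkene, is tolerated by the polyene, and cannot lead to lactonisation because the ester arm lies trans to C4 across C2=C3.

**Compound list**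
1 | benzoic acid | OC(=O)c1ccccc1 | starting material
2 | cyclohexa-2,5-diene-1-carboxylic acid | OC(=O)C1C=CCC=C1 | intermediate
3 | cyclohexa-2,5-diene-1-carbonyl chloride | ClC(=O)C1C=CCC=C1 | intermediate
4 | 1-(cyclohexa-2,5-dien-1-yl)-2-diazoethan-1-one | [N-]=[N+]=CC(=O)C1C=CCC=C1 | intermediate
5 | 2-(cyclohexa-2,5-dien-1-yl)ethen-1-one (dienylketene) | O=C=CC1C=CCC=C1 | intermediate
6 | 2-(cyclohexa-2,5-dien-1-yl)acetic acid | OC(=O)CC1C=CCC=C1 | intermediate
7 | (3aR,7R,7aR)-7-bromo-3a,6,7,7a-tetrahydro-1-benzofuran-2(3H)-one | O=C1C[C@@H]2C=CC[C@@H](Br)[C@@H]2O1 | intermediate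
8 | (3aS,7R,7aR)-7-bromohexahydro-1-benzofuran-2(3H)-one | O=C1C[C@@H]2CCC[C@@H](Br)[C@@H]2O1 | intermediate
9 | (3aS,7aR)-3a,4,5,7a-tetrahydro-1-benzofuran-2(3H)-one | O=C1C[C@@H]2CCC=C[C@@H]2O1 | intermediate
10 | (1R,6S)-6-(2-hydroxyethyl)cyclohex-2-en-1-ol | OCC[C@@H]1CCC=C[C@@H]1O | intermediate
11 | (1R,6S)-1-(TBSO)-6-[2-(TBSO)ethyl]cyclohex-2-ene | CC(C)(C)[Si](C)(C)OCC[C@@H]1CCC=C[C@@H]1O[Si](C)(C)C(C)(C)C | intermediate
12 | (4R,5R)-4-(TBSO)-5-[2-(TBSO)ethyl]cyclohex-2-en-1-one | CC(C)(C)[Si](C)(C)OCC[C@@H]1CC(=O)C=C[C@@H]1O[Si](C)(C)C(C)(C)C | intermediate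
13 | (4R,5R)-4-(TBSO)-5-[2-(TBSO)ethyl]-2-iodocyclohex-2-en-1-one | CC(C)(C)[Si](C)(C)OCC[C@@H]1CC(=O)C(I)=C[C@@H]1O[Si](C)(C)C(C)(C)C | intermediate
14 | methyl bromoacetate | COC(=O)CBr | starting material
15 | bromo(2-methoxy-2-oxoethyl)zinc | COC(=O)C[Zn]Br | intermediate
16 | methyl 2-{(3R,4R)-3-(TBSO)-4-[2-(TBSO)ethyl]-6-oxocyclohex-1-en-1-yl}acetate | COC(=O)CC1=C[C@H](O[Si](C)(C)C(C)(C)C)[C@H](CCO[Si](C)(C)C(C)(C)C)CC1=O | intermediate
17 | methyl 2-[(3R,4R)-3-(TBSO)-4-(2-hydroxyethyl)-6-oxocyclohex-1-en-1-yl]acetate | COC(=O)CC1=C[C@H](O[Si](C)(C)C(C)(C)C)[C@H](CCO)CC1=O | intermediate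
18 | methyl 2-[(3R,4R)-3-(TBSO)-6-oxo-4-(2-oxoethyl)cyclohex-1-en-1-yl]acetate | COC(=O)CC1=C[C@H](O[Si](C)(C)C(C)(C)C)[C@H](CC=O)CC1=O | intermediate
19 | 2-[(1S,6R)-6-(TBSO)-4-(2-methoxy-2-oxoethyl)-3-oxocyclohex-4-en-1-yl]acetic acid | COC(=O)CC1=C[C@H](O[Si](C)(C)C(C)(C)C)[C@H](CC(=O)O)CC1=O | intermediate
20 | 1,3-dioxoisoindolin-2-yl ester of 19 | COC(=O)CC1=C[C@H](O[Si](C)(C)C(C)(C)C)[C@H](CC(=O)ON2C(=O)c3ccccc3C2=O)CC1=O | intermediate
21 | 1-(trimethylsilyl)propyne | CC#C[Si](C)(C)C | starting material
22 | (2E,6E)-farnesyl bromide | CC(C)=CCC/C(C)=C/CC/C(C)=C/CBr | starting material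
23 | 3-(trimethylsilyl)prop-2-yn-1-yllithium | [Li]CC#C[Si](C)(C)C | intermediate
24 | trimethyl[(5E,9E)-6,10,14-trimethylpentadeca-5,9,13-trien-1-yn-1-yl]silane | C[Si](C)(C)C#CCC/C=C(\C)CC/C=C(\C)CCC=C(C)C | intermediate
25 | (5E,9E)-6,10,14-trimethylpentadeca-5,9,13-trien-1-yne | C#CCC/C=C(\C)CC/C=C(\C)CCC=C(C)C | intermediate
26 | dimethyl[(1E,5E,9E)-2,6,10,14-tetramethylpentadeca-1,5,9,13-tetraen-1-yl]alane | C[Al](C)/C=C(\C)CC/C=C(\C)CC/C=C(\C)CCC=C(C)C | intermediate
27 | (1E,5E,9E)-1-iodo-2,6,10,14-tetramethylpentadeca-1,5,9,13-tetraene | I/C=C(\C)CC/C=C(\C)CC/C=C(\C)CCC=C(C)C | intermediate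
28 | TBS ether of the target | COC(=O)CC1=C[C@H](O[Si](C)(C)C(C)(C)C)[C@H](C/C=C(\C)CC/C=C(\C)CC/C=C(\C)CCC=C(C)C)CC1=O | intermediate
29 | CNP0274044.1 | COC(=O)CC1=C[C@H](O)[C@H](C/C=C(\C)CC/C=C(\C)CC/C=C(\C)CCC=C(C)C)CC1=O | target

**Step count and risks**
Total step count: 19.
Longest linear sequence: 16 (steps 1–14, 18 and 19).

Steps most likely to fail:

Step 4. The catalyst may discriminate too weakly between the two enantiotopic alkenes of a substrate that carries only hydrogen at C5. NBS may also dehydrogenate the diene to the arene.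
- The fallback replaces catalyst control by a covalent auxiliary. It sets out from 6 and comes back at 7.
- Coupling of 6 with trans-2,5-bis(methoxymethyl)pyrrolidine (the enantiomer that leads to 7; EDC·HCl, HOBt, CH2Cl2) gives the C2-symmetric dienylacetamide F1.
- NBS in aqueous DME then closes the same ring through the amide oxygen, the alkenes now being diastereotopic, and gives the bromo iminium lactone F2.
- Water hydrolyses F2 in the flask to 7 and returns the auxiliary. Both antipodes of the auxiliary are available, and crystalline 7 can be enriched by recrystallisation.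

Step 18. The C1' radical may add to the enone of a second molecule or be reduced before nickel captures it. The enone may also bind low-valent nickel and slow turnover.
- The fallback forms the same bond by a two-electron palladium coupling. It sets out from 19 and comes back at 28.
- Hunsdiecker-type iododecarboxylation of 19 (PhI(OAc)2, I2, hν, 1,2-dichloroethane) gives the iodomethyl enone F5.
- Zinc insertion (Zn dust, LiCl, THF, 30 °C) gives the alkylzinc iodide F6, which tolerates enone and ester.
- Negishi coupling of F6 with 27 (PdCl2(dppf), THF, rt) should give 28 with retention of the alkene geometry.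

Step 11. Carbonyl addition of the zinc enolate to the C1 ketone, or proton transfer from the more acidic product, may outrun transmetalation.
- The fallback builds the acetate arm by carbonylation and avoids any enolate. It sets out from 12, which makes step 10 unnecessary, and comes back at 16.
- Morita–Baylis–Hillman hydroxymethylation of 12 (aq. HCHO, DMAP, THF, rt) gives the 2-(hydroxymethyl)enone F3.
- Methyl chloroformate and pyridine (CH2Cl2, 0 °C) give the allylic methyl carbonate F4.
- Palladium-catalysed decarboxylative carbonylation (Pd(OAc)2, PPh3, CO 20 bar, toluene, 50 °C) ionises F4. CO inserts at the unhindered CH2 terminus of the allyl complex, and the liberated methoxide closes the cycle to 16.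

**Further compounds**
F1 | step 4 | 2-(cyclohexa-2,5-dien-1-yl)-1-[trans-2,5-bis(methoxymethyl)pyrrolidin-1-yl]ethan-1-one (one enantiomer; the SMILES of F1 and F2 omit the configuration of the auxiliary) | COCC1CCC(COC)N1C(=O)CC1C=CCC=C1
F2 | step 4 | bromo iminium lactone (cation; ring skeleton and configuration of 7, C=O replaced by C=N+ of the auxiliary) | COCC1CCC(COC)[N+]1=C1C[C@@H]2C=CC[C@@H](Br)[C@@H]2O1
F3 | step 11 | (4R,5R)-4-(TBSO)-5-[2-(TBSO)ethyl]-2-(hydroxymethyl)cyclohex-2-en-1-one | OCC1=C[C@H](O[Si](C)(C)C(C)(C)C)[C@H](CCO[Si](C)(C)C(C)(C)C)CC1=O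
F4 | step 11 | methyl carbonate of F3 | COC(=O)OCC1=C[C@H](O[Si](C)(C)C(C)(C)C)[C@H](CCO[Si](C)(C)C(C)(C)C)CC1=O
F5 | step 18 | methyl 2-[3-(TBSO)-4-(iodomethyl)-6-oxocyclohex-1-en-1-yl]acetate, configuration as in 19 | COC(=O)CC1=C[C@H](O[Si](C)(C)C(C)(C)C)[C@H](CI)CC1=O
F6 | step 18 | alkylzinc iodide from F5 | COC(=O)CC1=C[C@H](O[Si](C)(C)C(C)(C)C)[C@H](C[Zn]I)CC1=O
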